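**Retrosynthetic overview** (atoms numbered in the order of the target SMILES; ring A = cyclopentane C4, C5, C6, C7, C10; ring B = trione ring C12, C13, C15, C22, C24, C31)
1. The strategy rests on ring B, which is cut at C12–C13 and C22–C24 after a final desilylation at O9. This gives the three-carbon bis-nucleophile C12–C31–C24 of β-diketone 14, which already carries ring A through C11 and the C25 acyl group on C24. The partner is the bis-electrophile C13–C15–C22 of malonyl chloride ester 19, with quaternary C15 fixed and its carbonyls differentiated (COCl becomes C13, CO2Me becomes C22).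
2. Diketone 14: C24–C31 by crossed Claisen condensation of ester 11 with ketone 13; C11=C12 by Wittig reaction, later reduced.
3. Ring A stereocentres: C10–H by palladium/formate hydrogenolysis (inversion) of an epoxide placed anti to the isopropenyl group; C7–O from that epoxide; C4 from (R)-limonene.
4. Ring A is formed first (C7–C10 aldol condensation of the limonene-derived keto aldehyde); ring B is formed last.
5. Fragment 2 (19): prenylation of dimethyl methylmalonate, enzymatic desymmetrisation, neutral acid chloride formation.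

Key step: step 15

Assumption: pig liver esterase is taken to hydrolyse the pro-S ester group of 17 (the sense known for 2-alkyl-2-methylmalonates with chains of five or more carbons), so that step 13 gives (R)-18; the fallback for step 13 does not depend on this.

**Fragment 1**

Step 1
Reactants: 1 (R)-(+)-limonene
Product: 2 (4R)-1-methyl-4-(prop-1-en-2-yl)-7-oxabicyclo[4.1.0]heptane (limonene 1,2-oxide, cis/trans mixture at the epoxide)
Conditions: mCPBA (1.0 equiv), NaHCO3, CH2Cl2, 0 °C
Reagents that add atoms: 3-chloroperoxybenzoic acid (mCPBA), O=C(OO)c1cccc(Cl)c1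
Why: Prilezhaev epoxidation should take the more electron-rich trisubstituted ring alkene and leave the isopropenyl group; the epoxide configuration is irrelevant because both its carbons become carbonyl carbons in step 2.

Step 2
Reactants: 2 (4R)-limonene 1,2-oxide
Product: 3 (3R)-6-oxo-3-(prop-1-en-2-yl)heptanal
Conditions: H5IO6, THF/H2O, 0 °C → rt
Reagents that add atoms: water, O
Why: Periodic acid hydrolyses the epoxide to the 1,2-diol in situ and cleaves it (Malaprade glycol cleavage) to the keto aldehyde, with the stereocentre (target C4) untouched.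

Step 3
Reactants: 3 (3R)-6-oxo-3-(prop-1-en-2-yl)heptanal
Product: 4 (5S)-2-methyl-5-(prop-1-en-2-yl)cyclopent-1-ene-1-carbaldehyde
Conditions: piperidine, AcOH (cat.), toluene, reflux (water removal)
Reagents that add atoms: none
Why: Intramolecular aldol condensation through the piperidine enamine of the aldehyde (5-enolexo attack of C10 on the ketone C7, then dehydration) closes ring A as the conjugated enal; the C4–H is not on the enolisable path, so the centre is kept.

Step 4
Reactants: 4 (5S)-2-methyl-5-(prop-1-en-2-yl)cyclopent-1-ene-1-carbaldehyde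
Product: 5 [(5S)-2-methyl-5-(prop-1-en-2-yl)cyclopent-1-en-1-yl]methanol
Conditions: NaBH4, CeCl3·7H2O, MeOH, 0 °C
Reagents that add atoms: none
Why: Luche reduction gives clean 1,2-reduction of the enal to the allylic alcohol.

Step 5
Reactants: 5 [(5S)-2-methyl-5-(prop-1-en-2-yl)cyclopent-1-en-1-yl]methanol
Product: 6 [(1R,2S,5R)-5-methyl-2-(prop-1-en-2-yl)-6-oxabicyclo[3.1.0]hexan-1-yl]methanol
Conditions: VO(acac)2 (cat.), t-BuOOH, CH2Cl2, 0 °C → rt
Reagents that add atoms: tert-butyl hydroperoxide, CC(C)(C)OO
Why: Hydroxyl-directed vanadium-catalysed epoxidation takes only the allylic-alcohol alkene and should deliver oxygen to the face anti to the isopropenyl group on the neighbouring carbon, which sets C7 (R, final) and places the C10–O bond for later inversion.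

Step 6
Reactants: 6 [(1R,2S,5R)-5-methyl-2-(prop-1-en-2-yl)-6-oxabicyclo[3.1.0]hexan-1-yl]methanol
Product: 8 methyl (2E)-3-[(1S,2S,5R)-5-methyl-2-(prop-1-en-2-yl)-6-oxabicyclo[3.1.0]hexan-1-yl]prop-2-enoate, via epoxy aldehyde 7 (not isolated)
Conditions: Dess–Martin periodinane, pyridine, CH2Cl2, 0 °C → rt; then Ph3P=CHCO2Me, rt
Reagents that add atoms: methyl (triphenylphosphoranylidene)acetate, COC(=O)C=P(c1ccccc1)(c1ccccc1)c1ccccc1
Why: Buffered Dess–Martin oxidation gives an epoxy aldehyde without α-hydrogen, which the stabilised ylide converts in the same flask into the (E)-enoate (Wittig reaction), forming C11=C12.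

Step 7
Reactants: 8 methyl (2E)-3-[(1S,2S,5R)-5-methyl-2-(prop-1-en-2-yl)-6-oxabicyclo[3.1.0]hexan-1-yl]prop-2-enoate
Product: 9 methyl (2E)-3-[(1S,2R,5R)-2-hydroxy-2-methyl-5-(prop-1-en-2-yl)cyclopentyl]prop-2-enoate
Conditions: Pd2(dba)3·CHCl3 (cat.), n-Bu3P, HCO2H, Et3N, 1,4-dioxane, rt
Reagents that add atoms: none
Why: In this palladium-catalysed formate hydrogenolysis of an alkenyloxirane, zerovalent palladium opens the allylic C10–O bond with inversion, and the hydride formed by decarboxylation of formate is delivered from palladium to the more substituted allyl terminus C10; the net inversion sets C10 (S) with C11 cis to the C7 hydroxyl and trans to the isopropenyl group, while C7–O and the enoate stay intact.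

Step 8
Reactants: 9 methyl (2E)-3-[(1S,2R,5R)-2-hydroxy-2-methyl-5-(prop-1-en-2-yl)cyclopentyl]prop-2-enoate
Product: 10 methyl (2E)-3-[(1S,2R,5R)-2-methyl-5-(prop-1-en-2-yl)-2-(triethylsilyloxy)cyclopentyl]prop-2-enoate
Conditions: Et3SiOTf, 2,6-lutidine, CH2Cl2, −78 → 0 °C
Reagents that add atoms: triethylsilyl trifluoromethanesulfonate, CC[Si](CC)(CC)OS(=O)(=O)C(F)(F)F
Why: Silyl triflate with a hindered base silylates the tertiary alcohol; protection at this stage prevents lactonisation after the reduction and masks the hydroxyl for the strongly basic steps.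

Step 9
Reactants: 10 methyl (2E)-3-[(1S,2R,5R)-2-methyl-5-(prop-1-en-2-yl)-2-(triethylsilyloxy)cyclopentyl]prop-2-enoate
Product: 11 methyl 3-[(1S,2R,5R)-2-methyl-5-(prop-1-en-2-yl)-2-(triethylsilyloxy)cyclopentyl]propanoate
Conditions: Mg, MeOH, 0 °C → rt
Reagents that add atoms: none
Why: Single-electron (dissolving-metal) conjugate reduction with magnesium in methanol saturates only the ester-conjugated C11=C12 bond and leaves the isolated isopropenyl alkene and the silyl ether alone.

Step 10
Reactants: 12 (2S)-2-methylbutanoic acid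
Product: 13 (3S)-3-methylpentan-2-one
Conditions: MeLi (2.2 equiv), Et2O, 0 °C; then inverse quench into cold aq. HCl
Reagents that add atoms: methyllithium, [Li]C
Why: Addition of methyllithium to the lithium carboxylate stops at the dilithium gem-diolate, which gives the methyl ketone only on work-up; the α-stereocentre is not enolised under these conditions.

Step 11
Reactants: 11 methyl 3-[(1S,2R,5R)-2-methyl-5-(prop-1-en-2-yl)-2-(triethylsilyloxy)cyclopentyl]propanoate; 13 (3S)-3-methylpentan-2-one
Product: 14 (3S)-3-methyl-8-[(1S,2R,5R)-2-methyl-5-(prop-1-en-2-yl)-2-(triethylsilyloxy)cyclopentyl]octane-4,6-dione (fragment 1)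
Conditions: 13 (2.5 equiv), LiN(i-Pr)2 (2.5 equiv), THF, −78 °C; then 11, −78 °C → rt; aq. NH4Cl
Reagents that add atoms: none
Why: Crossed Claisen condensation: kinetic deprotonation of 13 occurs only at its methyl group (C24), not at the stereogenic C27–H, and this enolate acylates the unhindered methyl ester (C24–C31 bond), the diketone being removed as its enolate by the excess of the inexpensive ketone enolate.

**Fragment 2**

Step 12
Reactants: 15 dimethyl 2-methylmalonate; 16 1-bromo-3-methylbut-2-ene
Product: 17 dimethyl 2-methyl-2-(3-methylbut-2-en-1-yl)malonate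
Conditions: NaH, THF, 0 °C; then 16, 0 °C → rt
Reagents that add atoms: none
Why: Malonic ester alkylation (SN2 at the primary allylic bromide) builds the quaternary carbon C15 in prochiral form.

Step 13
Reactants: 17 dimethyl 2-methyl-2-(3-methylbut-2-en-1-yl)malonate
Product: 18 (2R)-2-(methoxycarbonyl)-2,5-dimethylhex-4-enoic acid
Conditions: pig liver esterase, 0.1 M phosphate buffer pH 7.5, DMSO (10%), 25 °C, pH-stat (1 M NaOH); then HCl to pH 3, 0 °C
Reagents that add atoms: water, O
Why: Enzymatic desymmetrisation: the esterase hydrolyses one of the two enantiotopic ester groups (pro-S, see assumption) and stops at the half-ester, so the quaternary centre C15 is set by the enzyme's discrimination between the two groups.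

Step 14
Reactants: 18 (2R)-2-(methoxycarbonyl)-2,5-dimethylhex-4-enoic acid
Product: 19 methyl (2S)-2-(chlorocarbonyl)-2,5-dimethylhex-4-enoate (fragment 2)
Conditions: 1-chloro-N,N,2-trimethylprop-1-en-1-amine, CH2Cl2, 0 °C → rt; used directly
Reagents that add atoms: 1-chloro-N,N,2-trimethylprop-1-en-1-amine, CC(C)=C(Cl)N(C)C
Why: The α-chloroenamine (Ghosez reagent) forms the acid chloride under neutral conditions, so no HCl is present to add to the prenyl alkene or to lactonise the acid; the centre is untouched and only its descriptor changes (R to S) through the priority rules.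

**Union and completion**

Step 15
Reactants: 14 (3S)-3-methyl-8-[(1S,2R,5R)-2-methyl-5-(prop-1-en-2-yl)-2-(triethylsilyloxy)cyclopentyl]octane-4,6-dione; 19 methyl (2S)-2-(chlorocarbonyl)-2,5-dimethylhex-4-enoate
Product: 21 (6R)-3,5-dihydroxy-6-methyl-6-(3-methylbut-2-en-1-yl)-2-[(2S)-2-methylbutanoyl]-4-{[(1S,2R,5R)-2-methyl-5-(prop-1-en-2-yl)-2-(triethylsilyloxy)cyclopentyl]methyl}cyclohexa-2,4-dien-1-one, via acyclic triketo ester 20 (not isolated)
Conditions: LiN(i-Pr)2 (3.2 equiv), THF, −78 → −20 °C; 19, −78 °C → rt, then 40 °C; aq. citric acid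
Reagents that add atoms: none
Why: Two equivalents of LiN(i-Pr)2 convert 14 into its 1,3-dianion, the second proton being taken from the unbranched methylene C12 and not from the methine C27, and this terminal carbanion, the most nucleophilic site, attacks the acid chloride carbon of 19 (C12–C13 bond), the third equivalent of base then removing the newly acidic C12–H of triketo ester 20. On warming, the central enolate carbon C24 adds to the methyl ester carbonyl C22 in a 6-exo-trig Claisen (Dieckmann) closure of ring B and methoxide is expelled, the product leaving as its doubly deprotonated trione, which drives the sequence and shields the 2,2-dialkyl-1,3-dicarbonyl unit from retro-Claisen cleavage. The closest known reaction types are the terminal C-acylation of β-diketone dianions and the base-mediated Claisen cyclisation of triketo esters to acylcyclohexanetriones. No stereocentre is formed: C12 and C24 end as sp2 carbons, C15 is carried over unchanged because the acid chloride carbon can only become C13 and the ester carbon C22, and C4, C7, C10 and C27 are not touched. The step needs site selectivity (C12 before C24 and C27), chemoselectivity (COCl before CO2Me) and C- over O-acylation; these rest on the higher reactivity of the last-formed carbanion, the large reactivity gap between the two acyl groups of 19, and the reversibility of enol ester or enol lactone formation under the strongly basic conditions, where only the C-acylated trione dianion is a thermodynamic sink.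

Step 16
Reactants: 21 O-triethylsilyl ether of the target
Product: 22 (6R)-3,5-dihydroxy-4-{[(1S,2R,5R)-2-hydroxy-2-methyl-5-(prop-1-en-2-yl)cyclopentyl]methyl}-6-methyl-6-(3-methylbut-2-en-1-yl)-2-[(2S)-2-methylbutanoyl]cyclohexa-2,4-dien-1-one (target)
Conditions: HF·pyridine, pyridine, THF, 0 °C → rt
Reagents that add atoms: none
Why: Buffered fluoride desilylation frees the tertiary alcohol without the strong acid that could cyclise the enols onto the prenyl group or onto C7.

**Compound list**
1 | (R)-(+)-limonene | CC1=CC[C@@H](CC1)C(C)=C | starting material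
2 | (4R)-1-methyl-4-(prop-1-en-2-yl)-7-oxabicyclo[4.1.0]heptane (cis/trans mixture at the epoxide) | C=C(C)[C@@H]1CCC2(C)OC2C1 | intermediate
3 | (3R)-6-oxo-3-(prop-1-en-2-yl)heptanal | C=C(C)[C@@H](CC=O)CCC(C)=O | intermediate
4 | (5S)-2-methyl-5-(prop-1-en-2-yl)cyclopent-1-ene-1-carbaldehyde | C=C(C)[C@@H]1CCC(C)=C1C=O | intermediate
5 | [(5S)-2-methyl-5-(prop-1-en-2-yl)cyclopent-1-en-1-yl]methanol | C=C(C)[C@@H]1CCC(C)=C1CO | intermediate
6 | [(1R,2S,5R)-5-methyl-2-(prop-1-en-2-yl)-6-oxabicyclo[3.1.0]hexan-1-yl]methanol | C=C(C)[C@@H]1CC[C@@]2(C)O[C@@]12CO | intermediate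
7 | (1S,2S,5R)-5-methyl-2-(prop-1-en-2-yl)-6-oxabicyclo[3.1.0]hexane-1-carbaldehyde | C=C(C)[C@@H]1CC[C@@]2(C)O[C@@]12C=O | intermediate (not isolated)
8 | methyl (2E)-3-[(1S,2S,5R)-5-methyl-2-(prop-1-en-2-yl)-6-oxabicyclo[3.1.0]hexan-1-yl]prop-2-enoate | C=C(C)[C@@H]1CC[C@@]2(C)O[C@@]12/C=C/C(=O)OC | intermediate
9 | methyl (2E)-3-[(1S,2R,5R)-2-hydroxy-2-methyl-5-(prop-1-en-2-yl)cyclopentyl]prop-2-enoate | C=C(C)[C@@H]1CC[C@@](C)(O)[C@H]1/C=C/C(=O)OC | intermediate
10 | methyl (2E)-3-[(1S,2R,5R)-2-methyl-5-(prop-1-en-2-yl)-2-(triethylsilyloxy)cyclopentyl]prop-2-enoate | C=C(C)[C@@H]1CC[C@@](C)(O[Si](CC)(CC)CC)[C@H]1/C=C/C(=O)OC | intermediate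
11 | methyl 3-[(1S,2R,5R)-2-methyl-5-(prop-1-en-2-yl)-2-(triethylsilyloxy)cyclopentyl]propanoate | C=C(C)[C@@H]1CC[C@@](C)(O[Si](CC)(CC)CC)[C@H]1CCC(=O)OC | intermediate
12 | (2S)-2-methylbutanoic acid | CC[C@H](C)C(=O)O | starting material
13 | (3S)-3-methylpentan-2-one | CC[C@H](C)C(C)=O | intermediate
14 | (3S)-3-methyl-8-[(1S,2R,5R)-2-methyl-5-(prop-1-en-2-yl)-2-(triethylsilyloxy)cyclopentyl]octane-4,6-dione | C=C(C)[C@@H]1CC[C@@](C)(O[Si](CC)(CC)CC)[C@H]1CCC(=O)CC(=O)[C@@H](C)CC | intermediate
15 | dimethyl 2-methylmalonate | COC(=O)C(C)C(=O)OC | starting material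
16 | 1-bromo-3-methylbut-2-ene | CC(C)=CCBr | starting material
17 | dimethyl 2-methyl-2-(3-methylbut-2-en-1-yl)malonate | COC(=O)C(C)(CC=C(C)C)C(=O)OC | intermediate
18 | (2R)-2-(methoxycarbonyl)-2,5-dimethylhex-4-enoic acid | OC(=O)[C@@](C)(CC=C(C)C)C(=O)OC | intermediate
19 | methyl (2S)-2-(chlorocarbonyl)-2,5-dimethylhex-4-enoate | ClC(=O)[C@@](C)(CC=C(C)C)C(=O)OC | intermediate
20 | methyl (2R,8S)-2,8-dimethyl-2-(3-methylbut-2-en-1-yl)-4-{[(1S,2R,5R)-2-methyl-5-(prop-1-en-2-yl)-2-(triethylsilyloxy)cyclopentyl]methyl}-3,5,7-trioxodecanoate (C4 of the chain present as enolate) | C=C(C)[C@@H]1CC[C@@](C)(O[Si](CC)(CC)CC)[C@H]1CC(C(=O)[C@@](C)(CC=C(C)C)C(=O)OC)C(=O)CC(=O)[C@@H](C)CC | intermediate (not isolated)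
21 | (6R)-3,5-dihydroxy-6-methyl-6-(3-methylbut-2-en-1-yl)-2-[(2S)-2-methylbutanoyl]-4-{[(1S,2R,5R)-2-methyl-5-(prop-1-en-2-yl)-2-(triethylsilyloxy)cyclopentyl]methyl}cyclohexa-2,4-dien-1-one | C=C(C)[C@@H]1CC[C@@](C)(O[Si](CC)(CC)CC)[C@H]1CC1=C(O)[C@@](C)(CC=C(C)C)C(=O)C(C(=O)[C@@H](C)CC)=C1O | intermediate
22 | (6R)-3,5-dihydroxy-4-{[(1S,2R,5R)-2-hydroxy-2-methyl-5-(prop-1-en-2-yl)cyclopentyl]methyl}-6-methyl-6-(3-methylbut-2-en-1-yl)-2-[(2S)-2-methylbutanoyl]cyclohexa-2,4-dien-1-one | C=C(C)[C@@H]1CC[C@@](C)(O)[C@H]1CC1=C(O)[C@@](C)(CC=C(C)C)C(=O)C(C(=O)[C@@H](C)CC)=C1O | target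

**Step count**
Total: 16 steps. Longest linear sequence: 12 steps (steps 1–9, 11, 15, 16).

**Steps most likely to fail**

Step 15 (key step). The acid chloride may acylate an enolate oxygen instead of C12, the dianion may be consumed by proton transfer from the acylated product, the C24 enolate may fail to add to the hindered ester, and proton exchange at C27 would erode that centre. The fallback sets out from 18 and 14 and returns at 21. Acid 18 is treated with carbonyldiimidazole to give methyl (2R)-2-(1H-imidazole-1-carbonyl)-2,5-dimethylhex-4-enoate F1. This softer acyl donor is added at −78 °C to the dianion of 14 (LiN(i-Pr)2, 2.2 equiv), where the imidazolide that is set free serves as base for the new acidic proton. Triketo ester 20 is then isolated after mild acidic work-up and closed in a separate Dieckmann step under equilibrating conditions (NaOMe, MeOH, 50 °C) to give 21.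

Step 7. Ionisation of the fully substituted allylic C–O bond must occur on the face syn to the isopropenyl group and may be slow; isomerisation of the allylpalladium intermediate before hydride delivery would then erode the inversion at C10, and β-hydride elimination would give a diene. The fallback sets out from 6 and returns at 10, and fixes C10 by thermodynamic control instead. Alcohol 6 is oxidised (Dess–Martin periodinane, then NaClO2, NaH2PO4, 2-methylbut-2-ene) to (1S,2S,5R)-5-methyl-2-(prop-1-en-2-yl)-6-oxabicyclo[3.1.0]hexane-1-carboxylic acid F2 and methylated (Me3SiCHN2) to methyl (1S,2S,5R)-5-methyl-2-(prop-1-en-2-yl)-6-oxabicyclo[3.1.0]hexane-1-carboxylate F3. Reductive cleavage of the Cα–O bond with SmI2 (THF/MeOH, −78 °C), followed by equilibration with NaOMe in MeOH, should give methyl (1S,2R,5R)-2-hydroxy-2-methyl-5-(prop-1-en-2-yl)cyclopentane-1-carboxylate F4, the epimer in which the ester is trans to both the isopropenyl and the methyl group. Silylation (Et3SiOTf, 2,6-lutidine) gives methyl (1S,2R,5R)-2-methyl-5-(prop-1-en-2-yl)-2-(triethylsilyloxy)cyclopentane-1-carboxylate F5, and i-Bu2AlH at −78 °C gives (1S,2R,5R)-2-methyl-5-(prop-1-en-2-yl)-2-(triethylsilyloxy)cyclopentane-1-carbaldehyde F6. Wittig reaction of F6 with Ph3P=CHCO2Me gives 10.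

Step 13. The enzyme may discriminate poorly between the two enantiotopic ester groups, or may hydrolyse the pro-R group. The fallback sets out from 17 and returns at 18. Diester 17 is mono-saponified (KOH, 1 equiv, MeOH) to racemic 2-(methoxycarbonyl)-2,5-dimethylhex-4-enoic acid F7. This is resolved by fractional crystallisation of 1-phenylethan-1-aminium (2R)-2-(methoxycarbonyl)-2,5-dimethylhex-4-enoate F8 (the enantiomer of the amine that gives the less soluble salt with the (R)-acid is used). Cold dilute acid then liberates 18.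

**Further compounds**
F1 | step 15 | methyl (2R)-2-(1H-imidazole-1-carbonyl)-2,5-dimethylhex-4-enoate | O=C(n1ccnc1)[C@@](C)(CC=C(C)C)C(=O)OC
F2 | step 7 | (1S,2S,5R)-5-methyl-2-(prop-1-en-2-yl)-6-oxabicyclo[3.1.0]hexane-1-carboxylic acid | C=C(C)[C@@H]1CC[C@@]2(C)O[C@@]12C(=O)O
F3 | step 7 | methyl (1S,2S,5R)-5-methyl-2-(prop-1-en-2-yl)-6-oxabicyclo[3.1.0]hexane-1-carboxylate | C=C(C)[C@@H]1CC[C@@]2(C)O[C@@]12C(=O)OC
F4 | step 7 | methyl (1S,2R,5R)-2-hydroxy-2-methyl-5-(prop-1-en-2-yl)cyclopentane-1-carboxylate | C=C(C)[C@@H]1CC[C@@](C)(O)[C@H]1C(=O)OC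
F5 | step 7 | methyl (1S,2R,5R)-2-methyl-5-(prop-1-en-2-yl)-2-(triethylsilyloxy)cyclopentane-1-carboxylate | C=C(C)[C@@H]1CC[C@@](C)(O[Si](CC)(CC)CC)[C@H]1C(=O)OC
F6 | step 7 | (1S,2R,5R)-2-methyl-5-(prop-1-en-2-yl)-2-(triethylsilyloxy)cyclopentane-1-carbaldehyde | C=C(C)[C@@H]1CC[C@@](C)(O[Si](CC)(CC)CC)[C@H]1C=O
F7 | step 13 | racemic 2-(methoxycarbonyl)-2,5-dimethylhex-4-enoic acid | OC(=O)C(C)(CC=C(C)C)C(=O)OC
F8 | step 13 | 1-phenylethan-1-aminium (2R)-2-(methoxycarbonyl)-2,5-dimethylhex-4-enoate (the structure does not show the hand of the amine) | CC([NH3+])c1ccccc1.[O-]C(=O)[C@@](C)(CC=C(C)C)C(=O)OC
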